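**Retrosynthetic overview**
1. Target 24 ⇒ final E-selective Wittig olefination between lactone phosphonium salt 22 (fragment B) and butenolide aldehyde 12 (fragment A).
2. Aldehyde 12 ⇒ periodic acid cleavage of terminal epoxide 11, the epoxide serving as a masked aldehyde carried from farnesol.
3. Butenolide 11 ⇒ ring-closing metathesis of acrylate 10; this is the only ring closed in the route.
4. Acrylate 10 ⇒ allylic alcohol 8 ⇒ 10,11-epoxyfarnesyl bromide 5 + methallyl alcohol dianion; 5 ⇐ (2E,6E)-farnesol 1, which supplies both E trisubstituted alkenes.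
5. Ring order: the saturated γ-lactone ring, with its (S) centre, is present from the start in (S)-5-oxotetrahydrofuran-2-carboxylic acid 13; the butenolide ring is closed at step 6; the two are joined at step 13.

Assumption: the bromohydrin/epoxide carbon of 2–5, 8, 10 and 11 is carried as a racemate (it is excised in step 7), and C-3 of 21 and 22 is an epimer mixture (it becomes sp2 in step 13); neither affects the target.

**Fragment A (steps 1–7)**

Step 1
Reactants: 1 (2E,6E)-farnesol
Product: 2 (2E,6E)-10-bromo-3,7,11-trimethyldodeca-2,6-diene-1,11-diol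
Conditions: NBS (1.1 equiv), THF/H2O (2:1), 0 °C
Reagents that add atoms: N-bromosuccinimide, O=C1CCC(=O)N1Br (gives Br); water, O (gives OH)
Why: Terminal-selective bromohydrin formation, because in aqueous THF the terminal trisubstituted alkene is the most exposed and water opens the bromonium ion at the tertiary carbon; the new C-10 centre is racemic and is removed in step 7.

Step 2
Reactants: 2 (2E,6E)-10-bromo-3,7,11-trimethyldodeca-2,6-diene-1,11-diol
Product: 3 (2E,6E)-10,11-epoxy-3,7,11-trimethyldodeca-2,6-dien-1-ol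
Conditions: K2CO3, MeOH, rt
Reagents that add atoms: none
Why: Intramolecular Williamson etherification, in which the tertiary alkoxide displaces the neighbouring secondary bromide to close the epoxide without touching the allylic alcohol.

Step 3
Reactants: 3 (2E,6E)-10,11-epoxy-3,7,11-trimethyldodeca-2,6-dien-1-ol
Product: 5 (2E,6E)-1-bromo-10,11-epoxy-3,7,11-trimethyldodeca-2,6-diene, via allylic mesylate 4 (not isolated)
Conditions: MsCl, Et3N, THF, −40 °C; then LiBr, THF, 0 °C
Reagents that add atoms: lithium bromide LiBr, [Li+].[Br-] (Br of 5); methanesulfonyl chloride, CS(=O)(=O)Cl (mesyl group, present only in intermediate 4)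
Why: Mesylation followed by SN2 bromide displacement is non-acidic, so the epoxide survives and the 2E alkene geometry is kept.

Step 4
Reactants: 5 (2E,6E)-1-bromo-10,11-epoxy-3,7,11-trimethyldodeca-2,6-diene; 6 2-methylprop-2-en-1-ol
Product: 8 (5E,9E)-13,14-epoxy-6,10,14-trimethyl-2-methylidenepentadeca-5,9-dien-1-ol, via dilithio dianion 7 (not isolated)
Conditions: 6 (3 equiv), n-BuLi (6 equiv), TMEDA, Et2O/hexane, 0 °C → rt; then 5, THF, −78 → 0 °C; H2O quench
Reagents that add atoms: n-BuLi, [Li]CCCC (lithium, present only in intermediate 7)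
Why: SN2 allyl–allyl alkylation of the C,O-dianion of methallyl alcohol at the primary allylic bromide; both carbon termini of the dianion give the same product, and the hindered trisubstituted epoxide is much slower to react at low temperature.

Step 5
Reactants: 8 (5E,9E)-13,14-epoxy-6,10,14-trimethyl-2-methylidenepentadeca-5,9-dien-1-ol; 9 acryloyl chloride
Product: 10 (5E,9E)-13,14-epoxy-6,10,14-trimethyl-2-methylidenepentadeca-5,9-dien-1-yl prop-2-enoate
Conditions: 9, Et3N, DMAP (cat.), CH2Cl2, −20 → 0 °C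
Reagents that add atoms: none
Why: Simple O-acylation (esterification) of the primary allylic alcohol installs the second alkene for the ring closure.

Step 6
Reactants: 10 (5E,9E)-13,14-epoxy-6,10,14-trimethyl-2-methylidenepentadeca-5,9-dien-1-yl prop-2-enoate
Product: 11 4-[(3E,7E)-11,12-epoxy-4,8,12-trimethyltrideca-3,7-dien-1-yl]furan-2(5H)-one
Conditions: second-generation Grubbs catalyst RuCl2(=CHPh)(PCy3)(H2IMes) (5 mol%), CH2Cl2 (5 mM), 40 °C
Reagents that add atoms: none
Why: Ring-closing metathesis of the acrylate with the 1,1-disubstituted alkene gives the five-membered butenolide with loss of ethene; any closure onto the internal trisubstituted chain alkenes would need a four-, eight- or larger-membered ring, so they stay as spectators.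

Step 7
Reactants: 11 4-[(3E,7E)-11,12-epoxy-4,8,12-trimethyltrideca-3,7-dien-1-yl]furan-2(5H)-one
Product: 12 (4E,8E)-4,8-dimethyl-11-(5-oxo-2,5-dihydrofuran-3-yl)undeca-4,8-dienal
Conditions: H5IO6, THF/H2O, 0 °C
Reagents that add atoms: none
Why: Periodic acid hydrolyses the epoxide and cleaves the resulting glycol in one pot (glycol cleavage), releasing acetone and the aldehyde while leaving the alkenes and butenolide untouched.

**Fragment B (steps 8–12)**

Step 8
Reactants: 13 (S)-5-oxotetrahydrofuran-2-carboxylic acid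
Product: 14 (S)-5-(hydroxymethyl)dihydrofuran-2(3H)-one
Conditions: BH3·SMe2, THF, 0 °C → rt; MeOH quench
Reagents that add atoms: none
Why: Chemoselective borane reduction of the carboxylic acid in the presence of the lactone; the stereocentre is not involved.

Step 9
Reactants: 14 (S)-5-(hydroxymethyl)dihydrofuran-2(3H)-one
Product: 15 (S)-5-oxotetrahydrofuran-2-carbaldehyde
Conditions: Dess–Martin periodinane, CH2Cl2, 0 °C → rt; non-aqueous work-up, used crude
Reagents that add atoms: none
Why: Dess–Martin oxidation is mild and near-neutral, which limits epimerisation and hydration of this labile α-acyloxy aldehyde.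

Step 10
Reactants: 15 (S)-5-oxotetrahydrofuran-2-carbaldehyde; 16 isopropyltriphenylphosphonium iodide
Product: 18 (S)-5-(2-methylprop-1-en-1-yl)dihydrofuran-2(3H)-one, via isopropylidene ylide 17 (not isolated)
Conditions: 16 (1.05 equiv), n-BuLi (1.0 equiv), THF, 0 °C; then 15, −78 °C → rt
Reagents that add atoms: none
Why: Wittig olefination with a non-stabilised ylide is far faster at the aldehyde than at the lactone carbonyl at −78 °C, and with no excess base the (S) centre from the chiral pool is kept.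

Step 11
Reactants: 18 (S)-5-(2-methylprop-1-en-1-yl)dihydrofuran-2(3H)-one
Product: 21 (3RS,5S)-3-bromo-5-(2-methylprop-1-en-1-yl)dihydrofuran-2(3H)-one, via lithium enolate 19 (not isolated), via silyl ketene acetal 20 (not isolated)
Conditions: LiN(i-Pr)2, THF, −78 °C; Me3SiCl; then NBS, THF, −78 °C; aqueous work-up
Reagents that add atoms: N-bromosuccinimide, O=C1CCC(=O)N1Br (Br of 21); LiN(i-Pr)2, [Li]N(C(C)C)C(C)C (lithium, only in intermediate 19); Me3SiCl, C[Si](C)(C)Cl (Me3Si, only in intermediate 20)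
Why: α-Bromination through the silyl ketene acetal, which is far more nucleophilic towards NBS than the trisubstituted alkene; C-5 is untouched and the C-3 epimer mixture is irrelevant.

Step 12
Reactants: 21 (3RS,5S)-3-bromo-5-(2-methylprop-1-en-1-yl)dihydrofuran-2(3H)-one
Product: 22 [(3RS,5S)-5-(2-methylprop-1-en-1-yl)-2-oxotetrahydrofuran-3-yl]triphenylphosphonium bromide
Conditions: PPh3, THF, reflux
Reagents that add atoms: triphenylphosphine, c1ccc(cc1)P(c1ccccc1)c1ccccc1
Why: SN2 quaternisation of the activated α-bromo lactone under neutral conditions, which do not ionise the allylic lactone C–O bond.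

**Fragment coupling**

Step 13
Reactants: 22 [(3RS,5S)-5-(2-methylprop-1-en-1-yl)-2-oxotetrahydrofuran-3-yl]triphenylphosphonium bromide; 12 (4E,8E)-4,8-dimethyl-11-(5-oxo-2,5-dihydrofuran-3-yl)undeca-4,8-dienal
Product: 24 (3E,5S)-3-[(4E,8E)-4,8-dimethyl-11-(5-oxo-2,5-dihydrofuran-3-yl)undeca-4,8-dien-1-ylidene]-5-(2-methylprop-1-en-1-yl)dihydrofuran-2(3H)-one, via lactone ylide 23 (not isolated)
Conditions: 22 (1.3 equiv), Et3N, CH2Cl2, rt; then 12, rt → 40 °C
Reagents that add atoms: none
Why: Wittig olefination with an ester-stabilised ylide gives the E-alkylidene lactone under thermodynamic control, and the base-free conditions leave the butenolide and the (S) centre untouched.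

**Compound list**
1 | (2E,6E)-farnesol | CC(C)=CCC/C(C)=C/CC/C(C)=C/CO | starting material
2 | (2E,6E)-10-bromo-3,7,11-trimethyldodeca-2,6-diene-1,11-diol (racemic at C-10) | CC(C)(O)C(Br)CC/C(C)=C/CC/C(C)=C/CO | intermediate
3 | (2E,6E)-10,11-epoxy-3,7,11-trimethyldodeca-2,6-dien-1-ol (racemic epoxide) | CC1(C)OC1CC/C(C)=C/CC/C(C)=C/CO | intermediate
4 | (2E,6E)-10,11-epoxy-3,7,11-trimethyldodeca-2,6-dien-1-yl methanesulfonate | CC1(C)OC1CC/C(C)=C/CC/C(C)=C/COS(C)(=O)=O | intermediate
5 | (2E,6E)-1-bromo-10,11-epoxy-3,7,11-trimethyldodeca-2,6-diene | CC1(C)OC1CC/C(C)=C/CC/C(C)=C/CBr | intermediate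
6 | 2-methylprop-2-en-1-ol (methallyl alcohol) | CC(=C)CO | starting material
7 | lithium 2-(lithiomethyl)prop-2-en-1-olate (C,O-dianion of 6) | [Li]CC(=C)CO[Li] | intermediate
8 | (5E,9E)-13,14-epoxy-6,10,14-trimethyl-2-methylidenepentadeca-5,9-dien-1-ol | CC1(C)OC1CC/C(C)=C/CC/C(C)=C/CCC(=C)CO | intermediate
9 | acryloyl chloride | C=CC(=O)Cl | starting material
10 | (5E,9E)-13,14-epoxy-6,10,14-trimethyl-2-methylidenepentadeca-5,9-dien-1-yl prop-2-enoate | CC1(C)OC1CC/C(C)=C/CC/C(C)=C/CCC(=C)COC(=O)C=C | intermediate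
11 | 4-[(3E,7E)-11,12-epoxy-4,8,12-trimethyltrideca-3,7-dien-1-yl]furan-2(5H)-one | CC1(C)OC1CC/C(C)=C/CC/C(C)=C/CCC2=CC(=O)OC2 | intermediate
12 | (4E,8E)-4,8-dimethyl-11-(5-oxo-2,5-dihydrofuran-3-yl)undeca-4,8-dienal | O=CCC/C(C)=C/CC/C(C)=C/CCC1=CC(=O)OC1 | intermediate
13 | (S)-5-oxotetrahydrofuran-2-carboxylic acid | OC(=O)[C@@H]1CCC(=O)O1 | starting material
14 | (S)-5-(hydroxymethyl)dihydrofuran-2(3H)-one | OC[C@@H]1CCC(=O)O1 | intermediate
15 | (S)-5-oxotetrahydrofuran-2-carbaldehyde | O=C[C@@H]1CCC(=O)O1 | intermediate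
16 | isopropyltriphenylphosphonium iodide | CC(C)[P+](c1ccccc1)(c1ccccc1)c1ccccc1.[I-] | starting material
17 | isopropylidenetriphenylphosphorane | CC(C)=P(c1ccccc1)(c1ccccc1)c1ccccc1 | intermediate
18 | (S)-5-(2-methylprop-1-en-1-yl)dihydrofuran-2(3H)-one | CC(C)=C[C@@H]1CCC(=O)O1 | intermediate
19 | lithium (S)-5-(2-methylprop-1-en-1-yl)-4,5-dihydrofuran-2-olate | CC(C)=C[C@@H]1CC=C(O[Li])O1 | intermediate
20 | trimethyl{[(S)-5-(2-methylprop-1-en-1-yl)-4,5-dihydrofuran-2-yl]oxy}silane | CC(C)=C[C@@H]1CC=C(O[Si](C)(C)C)O1 | intermediate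
21 | (3RS,5S)-3-bromo-5-(2-methylprop-1-en-1-yl)dihydrofuran-2(3H)-one | CC(C)=C[C@@H]1CC(Br)C(=O)O1 | intermediate
22 | [(3RS,5S)-5-(2-methylprop-1-en-1-yl)-2-oxotetrahydrofuran-3-yl]triphenylphosphonium bromide | CC(C)=C[C@@H]1CC(C(=O)O1)[P+](c1ccccc1)(c1ccccc1)c1ccccc1.[Br-] | intermediate
23 | (S)-5-(2-methylprop-1-en-1-yl)-3-(triphenyl-λ5-phosphanylidene)dihydrofuran-2(3H)-one | CC(C)=C[C@@H]1CC(=P(c2ccccc2)(c2ccccc2)c2ccccc2)C(=O)O1 | intermediate
24 | (3E,5S)-3-[(4E,8E)-4,8-dimethyl-11-(5-oxo-2,5-dihydrofuran-3-yl)undeca-4,8-dien-1-ylidene]-5-(2-methylprop-1-en-1-yl)dihydrofuran-2(3H)-one | CC(C)=C[C@@H]1C/C(=C\CC/C(C)=C/CC/C(C)=C/CCC2=CC(=O)OC2)C(=O)O1 | target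

**Step count and risk**

Total steps: 13. Longest linear sequence: 8 (steps 1–7, then 13); the lactone branch is 6 (steps 8–12, then 13).

Three steps most likely to fail:

Step 4 (dianion allyl–allyl coupling; risks are Wurtz-type homocoupling, SN2′ attack and sluggish metalation). Fallback: set out from epoxy alcohol 3 and oxidise it with MnO2 (CH2Cl2, rt) to (2E,6E)-10,11-epoxyfarnesal F1. Methylenate this with Ph3P=CH2 (Ph3PCH3Br, KOt-Bu, THF, 0 °C) to the triene epoxide F2. Hydroborate the terminal vinyl group of F2 with 9-BBN-H (THF, 0 °C → rt) to the B-alkyl-9-BBN derivative F3, and couple it in the same flask with 2-bromoprop-2-en-1-ol under PdCl2(dppf)/aq. K3PO4 (THF/DMF, 50 °C, B-alkyl Suzuki–Miyaura coupling). This comes back to the route at compound 8, replacing steps 3 and 4.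

Step 6 (ring-closing metathesis to a trisubstituted butenolide; risks are slow closure at the 1,1-disubstituted alkene and acrylate oligomerisation). Fallback: set out from bromide 5 and alkylate it with the dianion of methyl acetoacetate (NaH, then n-BuLi, THF, 0 °C; γ-alkylation) to the β-keto ester F4. Convert F4 through its chelated sodium enolate into the (Z)-enol triflate F5 (NaH, PhNTf2, THF, 0 °C → rt). Stille coupling of F5 with Bu3SnCH2OH (Pd(PPh3)4, LiCl, dioxane, 90 °C) gives the (Z)-hydroxymethyl enoate F6, which lactonises in the flask. This comes back to the route at compound 11, replacing steps 4–6.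

Step 11 (α-bromination beside an electron-rich alkene, and the quaternisation that depends on it). Fallback: set out from lactone 18, deprotonate with LiN(i-Pr)2 (2.2 equiv, THF, −78 °C) and add ClP(O)(OEt)2 to form the enol phosphate F7. The excess base rearranges F7 by a 1,3-phosphorus shift to the α-phosphono lactone F8 on warming to rt. Horner–Wadsworth–Emmons reaction of F8 with aldehyde 12 (NaH, THF, 0 °C → rt) gives the alkylidene lactone, E isomer major, with the Z isomer removed by chromatography. This comes back to the route at compound 24, replacing steps 11–13.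

**Further compounds**
F1 | step 4 | (2E,6E)-10,11-epoxy-3,7,11-trimethyldodeca-2,6-dienal | CC1(C)OC1CC/C(C)=C/CC/C(C)=C/C=O
F2 | step 4 | (3E,7E)-11,12-epoxy-4,8,12-trimethyltrideca-1,3,7-triene | CC1(C)OC1CC/C(C)=C/CC/C(C)=C/C=C
F3 | step 4 | 9-[(3E,7E)-11,12-epoxy-4,8,12-trimethyltrideca-3,7-dien-1-yl]-9-borabicyclo[3.3.1]nonane | CC1(C)OC1CC/C(C)=C/CC/C(C)=C/CCB2C3CCCC2CCC3
F4 | step 6 | methyl (6E,10E)-14,15-epoxy-7,11,15-trimethyl-3-oxohexadeca-6,10-dienoate | CC1(C)OC1CC/C(C)=C/CC/C(C)=C/CCC(=O)CC(=O)OC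
F5 | step 6 | methyl (2Z,6E,10E)-14,15-epoxy-7,11,15-trimethyl-3-(trifluoromethylsulfonyloxy)hexadeca-2,6,10-trienoate | CC1(C)OC1CC/C(C)=C/CC/C(C)=C/CC/C(OS(=O)(=O)C(F)(F)F)=C/C(=O)OC
F6 | step 6 | methyl (2Z,6E,10E)-14,15-epoxy-3-(hydroxymethyl)-7,11,15-trimethylhexadeca-2,6,10-trienoate | CC1(C)OC1CC/C(C)=C/CC/C(C)=C/CC/C(CO)=C/C(=O)OC
F7 | step 11 | diethyl (S)-5-(2-methylprop-1-en-1-yl)-4,5-dihydrofuran-2-yl phosphate | CC(C)=C[C@@H]1CC=C(OP(=O)(OCC)OCC)O1
F8 | step 11 | diethyl [(3RS,5S)-5-(2-methylprop-1-en-1-yl)-2-oxotetrahydrofuran-3-yl]phosphonate | CC(C)=C[C@@H]1CC(C(=O)O1)P(=O)(OCC)OCC
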